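3 questions stood on this flask, and each concerns how the charge was shared between the target and the other capture product. The winter run was this flask itself, followed to 15.0 s. The summer run had half the starting material.

| flask | starting material | first nucleophile | second nucleophile | remark | time |
|---|---|---|---|---|---|
| winter | 0.10 M | 0.30 M | 0.18 M | the very flask that is asked about, followed so far |  |
| summer | 0.050 M | 0.30 M | 0.18 M | run made earlier |  |
| flask | 0.10 M | 0.300 M | 0.180 M |  | 2.0 min |

| run | time / s | other capture product / % | target / % |
|---|---|---|---|
| winter | 10.0 | 3.3 | 6.0 |
| winter | 12.0 | 3.6 | 7.8 |
| winter | 15.0 | 4.8 | 10.5 |
| summer | 10.0 | 2.5 | 6.2 |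
| summer | 25.0 | 7.5 | 17.5 |
| summer | 40.0 | 11.9 | 24.2 |
| summer | 60.0 | 15.4 | 31.4 |
| summer | 90.0 | 19.7 | 38.5 |
| summer | 120 | 21.3 | 42.7 |

(each reading ± 0.5 percentage points)

* ratio of other capture product to target at 3.0 s
* ratio of other capture product to target at 2.0 min
* which of other capture product and target there is more of at 2.0 min

- the numbers in the tables scatter with a standard deviation of 0.5 percentage points

I read the runs as a ladder, fastest rung first. The sharing came first. By 10.0 s the summer ratio of other capture product to target already stood at 0.403, but readings that small scatter widely, so the ratio was best watched late. Over the last 3 summer readings it was 0.501. Both runs had the same nucleophile charges, so they could not test how the ratio follows them. I assumed that each nucleophile captures in proportion to its concentration. The ratio times c(first nucleophile) over c(second nucleophile) was then 0.835, and I carried this as the selectivity factor.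

The starting material came next. The first summer reading gave a capture pace of 0.00870 s⁻¹. That pace counted captured product, not the loss of starting material, so I took no half-life from it. The winter run stood at 9.30% captured at 10.0 s against 8.70% in summer, so I used the summer percentages for this flask.

The nucleophiles were slowest. From those percentages at 120 s I estimated that this flask had used 14.2% of its first nucleophile and 11.8% of its second, less than the 64.0% of starting material captured. So I reckoned 0.501 at 3.0 s and, for what was forming at 2.0 min, 0.515, with target ahead.

The forecast said 0.45 and 0.53, with target ahead, and that the ratio “should drift up slightly as the second nucleophile is consumed”. Its early value was lower than mine, and its late value higher.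

The flask gave 0.470 at 3.0 s and 0.509 at 2.0 min, with 41.8% of target against 21.2% of other capture product, so target led.

    starting material → intermediate (k = 0.0170 s⁻¹)
    first nucleophile + intermediate → target (k = 0.690 M⁻¹ s⁻¹)
    second nucleophile + intermediate → other capture product (k = 0.540 M⁻¹ s⁻¹)
    intermediate → solvolysis product (k = 0.0890 s⁻¹)
    first nucleophile + target → over-reaction product (k = 0.00300 M⁻¹ s⁻¹)

At 0.560 min in this flask the intermediate passed into target 2.1 times as fast as into other capture product, where the selectivity factor and the charges give 2.00. With the first nucleophile cut to 0.075 M, the factor gives a ratio of 2.00, and that neighbour flask stood at 1.96 at 2.0 min.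

The runs were generated by integration for substances that don't exist, noise included.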